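## The problem

The target is a flavonol: a 4H-chromen-4-one (ring A fused to the pyranone ring C) carrying the catechol ring B at C2. It has no stereocenter, so nothing has to be set or relayed. The difficulty is regiochemical: five oxygens of one quercetin core must end in three states, an acetate on O3, hydrogen sulfates on O7, O3' and O4', and a free hydroxyl on O5. The aryl hydrogen sulfates are ionic and acid-labile and cannot be carried through organometallic steps or chromatography on silica. The 3-acetate is an enol ester that bases and nucleophiles remove or move. Both therefore come at the very end, the acetate first, with nothing basic after it. The feature used is the polyketide pattern of ring A: oxygen sits on the alternate carbons C5, C7 and C8a and the C4 carbonyl on C4a. Ring A is thus the folded form of a chain C5(=O)–C6–C7(=O)–C8–C8a(O)–C4a–C4(=O), in which C4a is the alpha carbon of the C4 carbonyl and C5 an acyl carbon. Closing C4a–C5 by a Claisen condensation builds ring A with its oxygens in place; the former ester oxygen becomes the 5-hydroxyl, peri to the C4 carbonyl and chelated to it, which separates O5 from O7 without a protecting group.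

## Retrosynthesis

Flavone numbering is used for all atoms that end up in the chromenone, also in the monocyclic precursors.

**19 ⇒ 18.** The three O–S bonds are cut first, giving quercetin 3-acetate 18. Carrying protected sulfates through the route would cost more steps and still end with an unmasking on a polyanion. The forward reaction must sulfate O7, O3' and O4', leave the chelated 5-hydroxyl alone and not disturb the enol acetate.

**18 ⇒ 17.** The three sulfation sites are masked as benzyl ethers in 17. Hydrogenolysis is neutral and non-nucleophilic, the only kind of unmasking the 3-acetate tolerates; silyl, acetal or acyl masks would need fluoride, acid or base at this point.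

**17 ⇒ 16 ⇒ 15.** The acetyl C–O bond is cut to the 3,5-diol 16, and the 3-hydroxyl is traced back to the methoxymethyl (MOM) ether 15. O3 needs a mask orthogonal to benzyl and stable to palladium, amide bases and methoxide. An allyl ether was considered and set aside, because an allyl ether of a 3-hydroxy-4-pyranone is a good leaving group towards zerovalent palladium and would be at risk in the cross-coupling below. The forward acetylation must choose O3 over O5, which the stronger six-membered chelate of the 5-hydroxyl should secure.

**15 ⇒ 14.** The O7–benzyl bond is cut. In 14 only two hydroxyls are free, the chelated 5-OH and the acidic 7-OH, so one equivalent of benzyl bromide should go to O7.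

**14 ⇒ 12 (key disconnection).** The C4a–C5 bond is cut and ring A opens to the keto ester arm of pyranone 12. The neighbouring cuts in ring C (O1–C8a, C2–C3, C4–C4a) all start from a bought phloroglucinol ring and are discussed below. This cut instead makes ring A from a chain, with O3 present from the first compound and O5 and O7 born different. The precursor is a monocyclic 4-pyranone with a four-carbon side chain. The forward reaction asks C4a, a ring carbon of the pyranone that is nucleophilic only through the dienolate of the C8 methylene, to acylate itself with the ester carbon C5; the cyclised triketone 13 then aromatises.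

**12 ⇒ 9 + 10, and 9 ⇒ 7.** The C6–C7 bond is cut to pyranylacetic acid 9 and potassium methyl malonate 10 (via imidazolide 11). The C7–C8 bond is then cut to the 2-methylpyranone 7 and CO2 (via lateral dienolate 8). A one-step acylation of 8 with a malonyl unit is not possible, because any such reagent has a more acidic methylene than the one being acylated.

**7 ⇒ 5 + 6.** The C2–C1' bond is cut to bromopyranone 5 and boronic acid 6. The C–Br bond of 5 is a vinylogous acyl bromide and an activated Suzuki partner, and ring B enters as a bought, fully protected piece.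

**5 ⇒ 4 ⇒ 3 ⇒ 2 ⇒ 1.** Functional group changes lead back to kojic acid 1: MOM protection of the enol in 4, bromination of allomaltol 3 at the enol carbon, and removal of the primary hydroxyl of 1 via chloride 2. Kojic acid supplies ring C with O3, O4 and the carbon that becomes C8.

## Roads not taken

**Alternative 1:** The cut is the C2=C3 double bond of ring C. The forward key step would heat the acyl ylide A1, 3,5-bis(benzyloxy)-2-{2-[2-(trimethylsilyl)ethoxy]-2-(triphenyl-λ5-phosphanylidene)acetyl}phenyl 3,4-bis(benzyloxy)benzoate, in toluene. The ylide carbon (future C3) would add to the aryl ester carbonyl (future C2) and loss of triphenylphosphine oxide would give A2, 5,7-bis(benzyloxy)-2-[3,4-bis(benzyloxy)phenyl]-3-[2-(trimethylsilyl)ethoxy]-4H-chromen-4-one.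
- Merits: ring A is bought with O5 and O7 in place, the closure is neutral, the regiochemistry is fixed by connectivity, and O3 arrives as a fluoride-labile ether orthogonal to benzyl.
- Weak points: an ester carbonyl is a poor Wittig acceptor, and the ylide is acyl-stabilised, fully substituted by the alkoxy group and attached to a 2,6-disubstituted aryl ketone. Making A1 needs an alpha-alkoxy-alpha-phosphonio ketone, which is awkward to prepare.
- Comparison: from A2 the endgame would be the one used here without the 7-O-benzylation, and the whole route would be two or three steps shorter. On length Alternative 1 is better. On risk the two key steps are about level, since neither has close precedent. The chosen plan sets against it that O3 is in place from the first compound and that ring B enters by a routine cross-coupling.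

**Alternative 2:** The cuts are C4a–C4, C4–C3 and O1–C2. PdCl2(PPh3)2, carbon monoxide and diethylamine would unite iodophenol A3 (3,5-bis(benzyloxy)-2-iodophenol), CO and alkyne A4 (1,2-bis(benzyloxy)-4-ethynylbenzene). Oxidative addition, CO insertion and acyl–alkynyl coupling would give an ortho-hydroxyaryl ynone, and amine-mediated 6-endo addition of the phenol would give A5, 5,7-bis(benzyloxy)-2-[3,4-bis(benzyloxy)phenyl]-4H-chromen-4-one.
- Merits: the most convergent plan, with three bonds and ring C formed in one flask from simple halves.
- Weak points: A5 has hydrogen at C3, so the oxygen that must carry the acetate would have to be added later by oxidising the C2–C3 enol ether bond in a molecule with four benzyl ethers and two electron-rich rings. The iodide of A3 sits between two oxygen substituents on a very electron-rich ring, so oxidative addition is slow. Direct coupling without CO (leading to a benzofuran) and 5-exo closure (aurone) compete.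
- Comparison: even with the extra oxidation this road would reach the common endgame in about nine steps, each with precedent. It is the better plan on step count and on certainty. The chosen plan sets against it only that C3 never has to be oxidised and that there is no aurone or benzofuran channel.

**Alternative 3:** The cut is O1–C8a. K2CO3 in DMF would enolise diketone A6, 1-[3,4-bis(benzyloxy)phenyl]-2-(methoxymethoxy)-3-(2,4,6-trifluorophenyl)propane-1,3-dione. The enolate oxygen on the ring B side would displace an ortho fluoride by addition–elimination and give A7, 2-[3,4-bis(benzyloxy)phenyl]-5,7-difluoro-3-(methoxymethoxy)-4H-chromen-4-one.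
- Merits: a dependable closure, since an ortho-fluoroaryl ketone is a good acceptor and the two ortho fluorides are equivalent; O3 is a MOM ether as in the chosen plan.
- Weak points: A7 still has fluorine where O5 and O7 belong. Two further substitutions by an oxygen nucleophile are needed, the second on a ring deactivated by the first alkoxy group, and alkoxide can also add at C2 and open ring C. Preparing A6 requires C-acylation of an alpha-alkoxy ketone enolate against O-acylation.
- Comparison: the length is about the same as the chosen plan, and its closure is better founded than the key step here, which is a real point in its favour. The chosen plan sets against it that the bond-forming step itself delivers both ring A oxygens as hydroxyls of different reactivity, with no fluorine-to-oxygen exchange on a base-sensitive chromenone.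

Key step: step 8

Remark on the chemistry: the target is drawn as the tris(hydrogen sulfate). It is assumed that this free acid form is meant; it would be obtained from the pyridinium salt by cation exchange, and kept as the sodium salt if it has to be stored.

## Route

Step 1
Reactants: 1 kojic acid (5-hydroxy-2-(hydroxymethyl)-4H-pyran-4-one)
Product: 2 2-(chloromethyl)-5-hydroxy-4H-pyran-4-one (chlorokojic acid)
Conditions: SOCl2 (neat), rt
Reagents that add atoms: thionyl chloride, O=S(Cl)Cl
Why: Chlorination of the primary, allylic-type alcohol through its chlorosulfite; the enolic 5-hydroxyl does not react, and this is the standard preparation of chlorokojic acid.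

Step 2
Reactants: 2 2-(chloromethyl)-5-hydroxy-4H-pyran-4-one
Product: 3 5-hydroxy-2-methyl-4H-pyran-4-one (allomaltol)
Conditions: Zn dust, conc. HCl, H2O, 70 °C
Reagents that add atoms: none
Why: Dissolving-metal hydrogenolysis of the activated C–Cl bond (a vinylogous alpha-chloro ketone); the pyranone and the enol are untouched, and this is the standard route to allomaltol.

Step 3
Reactants: 3 5-hydroxy-2-methyl-4H-pyran-4-one
Product: 4 6-bromo-5-hydroxy-2-methyl-4H-pyran-4-one
Conditions: NBS, MeCN, 0 °C to rt, dark
Reagents that add atoms: N-bromosuccinimide, O=C1CCC(=O)N1Br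
Why: Electrophilic bromination of the enol; the free 5-hydroxyl directs the electrophile to C6, the position that kojic acid and allomaltol use in halogenation and Mannich reactions, while C3 is not activated.

Step 4
Reactants: 4 6-bromo-5-hydroxy-2-methyl-4H-pyran-4-one
Product: 5 6-bromo-5-(methoxymethoxy)-2-methyl-4H-pyran-4-one
Conditions: MOMCl, iPr2NEt, CH2Cl2, 0 °C to rt
Reagents that add atoms: chloromethyl methyl ether, COCCl
Why: O-alkylation of the acidic enol with a reactive alpha-chloro ether; the MOM acetal is inert to palladium, aqueous base, amide bases and methoxide and leaves later under acid that benzyl ethers tolerate.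

Step 5
Reactants: 5 6-bromo-5-(methoxymethoxy)-2-methyl-4H-pyran-4-one; 6 3,4-bis(benzyloxy)phenylboronic acid
Product: 7 6-[3,4-bis(benzyloxy)phenyl]-5-(methoxymethoxy)-2-methyl-4H-pyran-4-one
Conditions: Pd(dppf)Cl2 (5 mol %), K2CO3, 1,4-dioxane/H2O, 85 °C
Reagents that add atoms: none
Why: Suzuki–Miyaura coupling; the C6–Br bond is a vinylogous acyl bromide and adds readily to zerovalent palladium, and the MOM ether, unlike an allyl ether, offers palladium no second point of attack.

Step 6
Reactants: 7 6-[3,4-bis(benzyloxy)phenyl]-5-(methoxymethoxy)-2-methyl-4H-pyran-4-one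
Product: 9 {6-[3,4-bis(benzyloxy)phenyl]-5-(methoxymethoxy)-4-oxo-4H-pyran-2-yl}acetic acid, via lithium dienolate 8 (not isolated)
Conditions: LiN(SiMe3)2 (1.2 equiv), THF, −78 °C; cannulate into CO2-saturated THF, −78 to 0 °C; cold 1 M HCl to pH 3
Reagents that add atoms: carbon dioxide, O=C=O; lithium bis(trimethylsilyl)amide, [Li]N([Si](C)(C)C)[Si](C)(C)C (its lithium stays only in intermediate 8)
Why: Lateral (vinylogous) deprotonation of the 2-methyl group of a 4-pyranone gives a dienolate that reacts with electrophiles at the exocyclic carbon, here in a carboxylation; inverse addition to excess CO2 keeps the more acidic product from quenching unreacted anion.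

Step 7
Reactants: 9 {6-[3,4-bis(benzyloxy)phenyl]-5-(methoxymethoxy)-4-oxo-4H-pyran-2-yl}acetic acid; 10 potassium methyl malonate
Product: 12 methyl 4-{6-[3,4-bis(benzyloxy)phenyl]-5-(methoxymethoxy)-4-oxo-4H-pyran-2-yl}-3-oxobutanoate, via acyl imidazolide 11 (not isolated)
Conditions: CDI, THF, rt; then 10, MgCl2, Et3N, THF/MeCN, rt to 45 °C; cold aq. citric acid
Reagents that add atoms: 1,1'-carbonyldiimidazole, O=C(n1ccnc1)n1ccnc1 (its imidazolyl group stays only in intermediate 11)
Why: Masamune–Brooks homologation: the acyl imidazolide C-acylates the magnesium enolate of the malonate half ester and the adduct loses CO2, giving the beta-keto ester under nearly neutral conditions that spare the MOM ether and the pyranone.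

Step 8
Reactants: 12 methyl 4-{6-[3,4-bis(benzyloxy)phenyl]-5-(methoxymethoxy)-4-oxo-4H-pyran-2-yl}-3-oxobutanoate
Product: 14 2-[3,4-bis(benzyloxy)phenyl]-5,7-dihydroxy-3-(methoxymethoxy)-4H-chromen-4-one, via triketone tautomer 13 (not isolated)
Conditions: Mg(OMe)2 (5 equiv), MeOH (0.01 M), reflux; then cold 1 M HCl
Reagents that add atoms: none
Why: Proposed new method: Mg(OMe)2 reversibly deprotonates the C6 methylene (keto ester enolate, unproductive) and the C8 methylene, whose anion is a dienolate spread through the pyranone onto O4 and C4a; C4a, the alpha carbon of that dienolate, adds to the magnesium-bound ester carbonyl C5, methoxide leaves, and triketone 13 enolises twice to the aromatic ring A of 14. The closest known reaction type is the Mg(OMe)2-induced Claisen cyclisation of 3,5,7-triketo esters to acylphloroglucinols; here the C2, C4 and C8a carbonyls of the chain are already tied up as ring C, so the nucleophile is a ring carbon of a 4-pyranone, which has not been shown. Ring A closes in a 6-(enolexo)-exo-trig mode. No stereocenter is formed. The step needs C-acylation at C4a to win over aldol closure, retro-Claisen cleavage and intermolecular condensation: attack from C8 would give a four-membered ring, the only carbonyl an aldol from C6 could reach is the vinylogous-ester C4 and that would give a bridged ring, methanol makes ester exchange degenerate, and high dilution disfavours dimerisation. Aromatisation to the chelated magnesium 5-phenoxide makes the closure irreversible and draws the unproductive enolate through the equilibrium. The ester oxygen ends as the chelated 5-hydroxyl and the ketone oxygen as the free 7-hydroxyl.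

Step 9
Reactants: 14 2-[3,4-bis(benzyloxy)phenyl]-5,7-dihydroxy-3-(methoxymethoxy)-4H-chromen-4-one
Product: 15 7-(benzyloxy)-2-[3,4-bis(benzyloxy)phenyl]-5-hydroxy-3-(methoxymethoxy)-4H-chromen-4-one
Conditions: BnBr (1.05 equiv), K2CO3, DMF, rt
Reagents that add atoms: benzyl bromide, BrCc1ccccc1
Why: Williamson etherification; the 7-hydroxyl is the more acidic and is free, while the 5-hydroxyl is held in a hydrogen bond to the C4 carbonyl, so one equivalent of halide alkylates O7 only, as is general for 5,7-dihydroxyflavones.

Step 10
Reactants: 15 7-(benzyloxy)-2-[3,4-bis(benzyloxy)phenyl]-5-hydroxy-3-(methoxymethoxy)-4H-chromen-4-one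
Product: 16 7-(benzyloxy)-2-[3,4-bis(benzyloxy)phenyl]-3,5-dihydroxy-4H-chromen-4-one
Conditions: conc. HCl (cat.), MeOH/THF, 50 °C
Reagents that add atoms: none
Why: Acid-catalysed acetal exchange removes the MOM group as dimethoxymethane; aryl benzyl ethers and the chromenone are stable to these conditions.

Step 11
Reactants: 16 7-(benzyloxy)-2-[3,4-bis(benzyloxy)phenyl]-3,5-dihydroxy-4H-chromen-4-one
Product: 17 7-(benzyloxy)-2-[3,4-bis(benzyloxy)phenyl]-5-hydroxy-4-oxo-4H-chromen-3-yl acetate
Conditions: Ac2O (1.1 equiv), pyridine, CH2Cl2, 0 °C
Reagents that add atoms: acetic anhydride, CC(=O)OC(C)=O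
Why: O-acylation; of the two hydroxyls the 5-OH sits in the stronger six-membered chelate and is the least reactive hydroxyl of a flavonol, so a slight excess of anhydride at low temperature should acetylate O3 alone.

Step 12
Reactants: 17 7-(benzyloxy)-2-[3,4-bis(benzyloxy)phenyl]-5-hydroxy-4-oxo-4H-chromen-3-yl acetate
Product: 18 2-(3,4-dihydroxyphenyl)-5,7-dihydroxy-4-oxo-4H-chromen-3-yl acetate (quercetin 3-acetate)
Conditions: H2 (1 atm), Pd/C (10%), EtOAc/THF, rt
Reagents that add atoms: none
Why: Catalytic hydrogenolysis of the three aryl benzyl ethers under neutral conditions in a non-nucleophilic solvent, so the enol acetate neither leaves nor migrates; the tetrasubstituted, conjugated C2–C3 bond of a flavone is reduced far more slowly than benzyl ethers are cleaved.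

Step 13
Reactants: 18 2-(3,4-dihydroxyphenyl)-5,7-dihydroxy-4-oxo-4H-chromen-3-yl acetate
Product: 19 2-[3,4-bis(sulfooxy)phenyl]-5-hydroxy-4-oxo-7-(sulfooxy)-4H-chromen-3-yl acetate
Conditions: SO3·pyridine (12 equiv), dry DMF/pyridine, 40 °C; then sulfonic acid resin (H+ form), H2O, 0 °C
Reagents that add atoms: sulfur trioxide pyridine complex, [O-]S(=O)(=O)[n+]1ccccc1
Why: O-sulfonation of phenols with an amine–SO3 complex, the usual way to flavonoid sulfates; the chelated 5-hydroxyl resists sulfation, excess reagent drives the second sulfation of the catechol, and dry, weakly basic conditions spare the acetate.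

## Compound list

1 | kojic acid (5-hydroxy-2-(hydroxymethyl)-4H-pyran-4-one) | OCc1cc(=O)c(O)co1 | starting material
2 | 2-(chloromethyl)-5-hydroxy-4H-pyran-4-one | ClCc1cc(=O)c(O)co1 | intermediate
3 | 5-hydroxy-2-methyl-4H-pyran-4-one | Cc1cc(=O)c(O)co1 | intermediate
4 | 6-bromo-5-hydroxy-2-methyl-4H-pyran-4-one | Cc1cc(=O)c(O)c(Br)o1 | intermediate
5 | 6-bromo-5-(methoxymethoxy)-2-methyl-4H-pyran-4-one | Cc1cc(=O)c(OCOC)c(Br)o1 | intermediate
6 | 3,4-bis(benzyloxy)phenylboronic acid | OB(O)c1ccc(OCc2ccccc2)c(OCc2ccccc2)c1 | starting material
7 | 6-[3,4-bis(benzyloxy)phenyl]-5-(methoxymethoxy)-2-methyl-4H-pyran-4-one | Cc1cc(=O)c(OCOC)c(-c2ccc(OCc3ccccc3)c(OCc3ccccc3)c2)o1 | intermediate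
8 | lithium 6-[3,4-bis(benzyloxy)phenyl]-5-(methoxymethoxy)-2-methylidene-2H-pyran-4-olate (lateral dienolate) | C=C1C=C(O[Li])C(OCOC)=C(c2ccc(OCc3ccccc3)c(OCc3ccccc3)c2)O1 | intermediate
9 | {6-[3,4-bis(benzyloxy)phenyl]-5-(methoxymethoxy)-4-oxo-4H-pyran-2-yl}acetic acid | OC(=O)Cc1cc(=O)c(OCOC)c(-c2ccc(OCc3ccccc3)c(OCc3ccccc3)c2)o1 | intermediate
10 | potassium methyl malonate (potassium 3-methoxy-3-oxopropanoate) | COC(=O)CC(=O)[O-].[K+] | starting material
11 | 1-({6-[3,4-bis(benzyloxy)phenyl]-5-(methoxymethoxy)-4-oxo-4H-pyran-2-yl}acetyl)-1H-imidazole | O=C(Cc1cc(=O)c(OCOC)c(-c2ccc(OCc3ccccc3)c(OCc3ccccc3)c2)o1)n1ccnc1 | intermediate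
12 | methyl 4-{6-[3,4-bis(benzyloxy)phenyl]-5-(methoxymethoxy)-4-oxo-4H-pyran-2-yl}-3-oxobutanoate | COC(=O)CC(=O)Cc1cc(=O)c(OCOC)c(-c2ccc(OCc3ccccc3)c(OCc3ccccc3)c2)o1 | intermediate
13 | 2-[3,4-bis(benzyloxy)phenyl]-3-(methoxymethoxy)-4a,6-dihydro-4H-chromene-4,5,7-trione (cyclised triketone, racemic at C4a, transient) | O=C1CC(=O)C=C2OC(c3ccc(OCc4ccccc4)c(OCc4ccccc4)c3)=C(OCOC)C(=O)C12 | intermediate
14 | 2-[3,4-bis(benzyloxy)phenyl]-5,7-dihydroxy-3-(methoxymethoxy)-4H-chromen-4-one | COCOc1c(-c2ccc(OCc3ccccc3)c(OCc3ccccc3)c2)oc2cc(O)cc(O)c2c1=O | intermediate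
15 | 7-(benzyloxy)-2-[3,4-bis(benzyloxy)phenyl]-5-hydroxy-3-(methoxymethoxy)-4H-chromen-4-one | COCOc1c(-c2ccc(OCc3ccccc3)c(OCc3ccccc3)c2)oc2cc(OCc3ccccc3)cc(O)c2c1=O | intermediate
16 | 7-(benzyloxy)-2-[3,4-bis(benzyloxy)phenyl]-3,5-dihydroxy-4H-chromen-4-one | Oc1c(-c2ccc(OCc3ccccc3)c(OCc3ccccc3)c2)oc2cc(OCc3ccccc3)cc(O)c2c1=O | intermediate
17 | 7-(benzyloxy)-2-[3,4-bis(benzyloxy)phenyl]-5-hydroxy-4-oxo-4H-chromen-3-yl acetate | CC(=O)Oc1c(-c2ccc(OCc3ccccc3)c(OCc3ccccc3)c2)oc2cc(OCc3ccccc3)cc(O)c2c1=O | intermediate
18 | 2-(3,4-dihydroxyphenyl)-5,7-dihydroxy-4-oxo-4H-chromen-3-yl acetate | CC(=O)Oc1c(-c2ccc(O)c(O)c2)oc2cc(O)cc(O)c2c1=O | intermediate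
19 | 2-[3,4-bis(sulfooxy)phenyl]-5-hydroxy-4-oxo-7-(sulfooxy)-4H-chromen-3-yl acetate | CC(=O)Oc1c(-c2ccc(OS(=O)(=O)O)c(OS(=O)(=O)O)c2)oc2cc(OS(=O)(=O)O)cc(O)c2c1=O | target

## Step count and least certain steps

Total: 13 steps. Longest linear sequence: 13 steps, from kojic acid 1 to 19; 6 and 10 are bought.

**Step 8 (key step, proposed new method).** C4a may fail to act as the nucleophile, so that the substrate rests as its keto ester enolate. Methoxide may instead add to ring C and open it, or cleave the C7 ketone by retro-Claisen methanolysis. The cause is that the C4a position of a 4-pyranone is reached only through a minor resonance form of the dienolate, while the ester is deactivated whenever C6 is deprotonated.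
- Fallback: give up the de novo ring A and use known flavone chemistry with the same ring B piece. It sets out from boronic acid 6 and comes back at 16.
- Purchased 5,7-dihydroxy-4H-chromen-4-one would be benzylated twice (BnBr, K2CO3, DMF, 80 °C) to 5,7-bis(benzyloxy)-4H-chromen-4-one F1.
- Oxidative boron–Heck arylation of F1 with 6 (Pd(O2CCF3)2, 2,2'-bipyridine, O2, DMSO; divalent palladium) would give 5,7-bis(benzyloxy)-2-[3,4-bis(benzyloxy)phenyl]-4H-chromen-4-one F2, the same compound as A5.
- Dimethyldioxirane in acetone/CH2Cl2 would epoxidise C2–C3 to racemic 5,7-bis(benzyloxy)-2-[3,4-bis(benzyloxy)phenyl]-2,3-epoxy-2,3-dihydro-4H-chromen-4-one F3.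
- Catalytic p-toluenesulfonic acid would open F3 to 5,7-bis(benzyloxy)-2-[3,4-bis(benzyloxy)phenyl]-3-hydroxy-4H-chromen-4-one F4.
- BCl3 in CH2Cl2 at −78 °C, which acts through chelation to the C4 carbonyl, would remove only the 5-O-benzyl group and give 16.

**Step 6.** Proton transfer from the product carboxylate to unreacted dienolate may stop the carboxylation early, and the vinylogous beta-keto acid 9 may lose CO2 on acidification or on standing, which would also undermine step 7.
- Fallback: it sets out from 7 and comes back at 12, without acid 9 and without step 7.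
- Dienolate 8 would be acylated with N-methoxy-N-methylacetamide to 6-[3,4-bis(benzyloxy)phenyl]-5-(methoxymethoxy)-2-(2-oxopropyl)-4H-pyran-4-one F5.
- The dianion of F5 (LiN(iPr)2, 2.2 equiv, THF, −78 °C) would be methoxycarbonylated at its terminal carbon with dimethyl carbonate, the classical terminal acylation of beta-diketone dianions, to give 12.

**Step 13.** Sulfation of the second catechol oxygen may stall, because the first sulfate puts charge and bulk next to it. Long reaction times in pyridine invite loss or migration of the 3-acetyl group.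
- Fallback: it sets out from 18 and comes back at 19, through neutral protected sulfates.
- 2,2,2-Trichloroethyl chlorosulfate with Et3N in THF at 0 °C would give 2-{3,4-bis[(2,2,2-trichloroethoxy)sulfonyloxy]phenyl}-5-hydroxy-4-oxo-7-[(2,2,2-trichloroethoxy)sulfonyloxy]-4H-chromen-3-yl acetate F6, which can be purified on silica.
- Zn dust and HCO2NH4 in MeOH would remove the trichloroethyl groups by reductive elimination, and cation exchange would give 19.

**Step 12.** Slow cleavage of the third benzyl ether may force long exposure, during which the C2–C3 bond may be reduced or the acetyl group may move to a freed phenol.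
- Fallback: Lewis-acid debenzylation in place of hydrogenation, setting out from 17 and coming back at 18.
- BCl3 with pentamethylbenzene as cation scavenger in CH2Cl2 at −78 °C cleaves aryl benzyl ethers and leaves esters alone. This fallback makes no new compound (F0).

## Further compounds

F1 | step 8 | 5,7-bis(benzyloxy)-4H-chromen-4-one | O=c1ccoc2cc(OCc3ccccc3)cc(OCc3ccccc3)c12
F2 | step 8 | 5,7-bis(benzyloxy)-2-[3,4-bis(benzyloxy)phenyl]-4H-chromen-4-one | O=c1cc(-c2ccc(OCc3ccccc3)c(OCc3ccccc3)c2)oc2cc(OCc3ccccc3)cc(OCc3ccccc3)c12
F3 | step 8 | 5,7-bis(benzyloxy)-2-[3,4-bis(benzyloxy)phenyl]-2,3-epoxy-2,3-dihydro-4H-chromen-4-one (racemic, cis-fused epoxide) | O=C1c2c(OCc3ccccc3)cc(OCc3ccccc3)cc2OC2(c3ccc(OCc4ccccc4)c(OCc4ccccc4)c3)OC12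
F4 | step 8 | 5,7-bis(benzyloxy)-2-[3,4-bis(benzyloxy)phenyl]-3-hydroxy-4H-chromen-4-one | Oc1c(-c2ccc(OCc3ccccc3)c(OCc3ccccc3)c2)oc2cc(OCc3ccccc3)cc(OCc3ccccc3)c2c1=O
F5 | step 6 | 6-[3,4-bis(benzyloxy)phenyl]-5-(methoxymethoxy)-2-(2-oxopropyl)-4H-pyran-4-one | CC(=O)Cc1cc(=O)c(OCOC)c(-c2ccc(OCc3ccccc3)c(OCc3ccccc3)c2)o1
F6 | step 13 | 2-{3,4-bis[(2,2,2-trichloroethoxy)sulfonyloxy]phenyl}-5-hydroxy-4-oxo-7-[(2,2,2-trichloroethoxy)sulfonyloxy]-4H-chromen-3-yl acetate | CC(=O)Oc1c(-c2ccc(OS(=O)(=O)OCC(Cl)(Cl)Cl)c(OS(=O)(=O)OCC(Cl)(Cl)Cl)c2)oc2cc(OS(=O)(=O)OCC(Cl)(Cl)Cl)cc(O)c2c1=O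
F0 | step 12 | none | none
A1 | alternative 1 | 3,5-bis(benzyloxy)-2-{2-[2-(trimethylsilyl)ethoxy]-2-(triphenyl-λ5-phosphanylidene)acetyl}phenyl 3,4-bis(benzyloxy)benzoate | C[Si](C)(C)CCOC(C(=O)c1c(OCc2ccccc2)cc(OCc2ccccc2)cc1OC(=O)c1ccc(OCc2ccccc2)c(OCc2ccccc2)c1)=P(c1ccccc1)(c1ccccc1)c1ccccc1
A2 | alternative 1 | 5,7-bis(benzyloxy)-2-[3,4-bis(benzyloxy)phenyl]-3-[2-(trimethylsilyl)ethoxy]-4H-chromen-4-one | C[Si](C)(C)CCOc1c(-c2ccc(OCc3ccccc3)c(OCc3ccccc3)c2)oc2cc(OCc3ccccc3)cc(OCc3ccccc3)c2c1=O
A3 | alternative 2 | 3,5-bis(benzyloxy)-2-iodophenol | Oc1cc(OCc2ccccc2)cc(OCc2ccccc2)c1I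
A4 | alternative 2 | 1,2-bis(benzyloxy)-4-ethynylbenzene | C#Cc1ccc(OCc2ccccc2)c(OCc2ccccc2)c1
A5 | alternative 2 | 5,7-bis(benzyloxy)-2-[3,4-bis(benzyloxy)phenyl]-4H-chromen-4-one | O=c1cc(-c2ccc(OCc3ccccc3)c(OCc3ccccc3)c2)oc2cc(OCc3ccccc3)cc(OCc3ccccc3)c12
A6 | alternative 3 | 1-[3,4-bis(benzyloxy)phenyl]-2-(methoxymethoxy)-3-(2,4,6-trifluorophenyl)propane-1,3-dione | COCOC(C(=O)c1ccc(OCc2ccccc2)c(OCc2ccccc2)c1)C(=O)c1c(F)cc(F)cc1F
A7 | alternative 3 | 2-[3,4-bis(benzyloxy)phenyl]-5,7-difluoro-3-(methoxymethoxy)-4H-chromen-4-one | COCOc1c(-c2ccc(OCc3ccccc3)c(OCc3ccccc3)c2)oc2cc(F)cc(F)c2c1=O
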